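Assumptions: (a) The sense of induction of the Rh/TADDOL‑phosphoramidite catalyst is assigned by analogy. Both ligand antipodes are equally accessible, and the one that delivers (2S,3R)‑4 is used. (b) Only substrates and products are numbered. Reagents appear under "Reagents that add atoms".

Target analysis: 4‑aryl‑1‑tetralone, (2S,3S,4R). C2‑Me and C3‑Me are cis, and C3‑Me and C4‑Ar are trans. C6 carries OMe (para to C8a, the carbonyl‑bearing ring carbon) and C7 carries OH (para to C4a).

## Retrosynthetic overview
1. The usual closure, C1–C8a Friedel–Crafts acylation of a 4,4‑diarylbutanoic acid, is deliberately avoided. The ketone is present before ring closure but is masked as a dithiane, so C2 cannot enolise.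
2. C4–C4a disconnection: the ArB‑stabilised benzylic cation closes onto ring A para to the free OH. This forms the only permanent ring and sets C4 trans to C3‑Me.
3. C1–ArA disconnection: an unprotected lithio‑phenoxide opens a γ‑lactone.
4. Key step: a Rh‑catalysed enantioselective desymmetrising arylation of meso‑2,3‑dimethylsuccinic anhydride fixes C2 and C3 (cis) in one catalytic C–C bond formation.
5. Ring order: anhydride and γ‑lactone (both temporary), then the dithiane (temporary) and the carbocycle in one pot.

## Route

**Step 1**
Reactants: 1, meso‑2,3‑dimethylsuccinic acid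
Product: 2, cis‑(3R,4S)‑3,4‑dimethyldihydrofuran‑2,5‑dione (meso anhydride)
Conditions: AcCl, reflux, 2 h; concentrate
Reagents that add atoms: none
Why: This is a dehydrative anhydride formation under non‑enolising conditions, so the cis (meso) relationship of the two methyl groups is retained.

**Step 2**
Reactants: 2, the meso anhydride; 3, 4‑bromo‑1,2‑dimethoxybenzene
Product: 4, (2S,3R)‑4‑(3,4‑dimethoxyphenyl)‑2,3‑dimethyl‑4‑oxobutanoic acid
Conditions: 3 (1.7 equiv), n‑BuLi, THF, −78 °C; Zn(OTf)2, to rt; then 2, [Rh(cod)Cl]2 (4 mol %), TADDOL‑derived P–NMe2 phosphoramidite (8 mol %), THF, 50 °C; 1 M HCl work‑up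
Reagents that add atoms: none beyond the numbered reactants (the aryl group comes from 3)
Why: In this Rh(I)‑catalysed enantioselective desymmetrising Negishi‑type acylation of a meso cyclic anhydride (Rovis‑type), the chiral Rh selects the enantiotopic acyl C–O bond next to the (R)‑carbon and transfers aryl from ArZnOTf, so the absolute configuration of future C2 and C3 is fixed in one step with the cis relationship inherited from 2.

**Step 3**
Reactants: 4, the keto acid
Product: 5, (3S,4R,5R)‑5‑(3,4‑dimethoxyphenyl)‑3,4‑dimethyldihydrofuran‑2(3H)‑one (3,4‑cis, 4,5‑trans)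
Conditions: L‑Selectride (2.2 equiv), THF, −78 °C; NaOH/H2O2 work‑up; 1 M HCl, CH2Cl2, rt; recrystallise to ≥98 % ee
Reagents that add atoms: none (hydride only)
Why: Felkin–Anh reduction of the α‑methyl aryl ketone and spontaneous γ‑lactonisation remove the epimerisable α‑keto centre and differentiate the two termini, while the new C5 centre is only a placeholder that is erased in Step 5, so any C5 epimer can be carried forward.

**Step 4**
Reactants: 5, the lactone; 6, 5‑bromo‑2‑methoxyphenol
Product: 7, (2S,3R,4R)‑4‑(3,4‑dimethoxyphenyl)‑4‑hydroxy‑1‑(3‑hydroxy‑4‑methoxyphenyl)‑2,3‑dimethylbutan‑1‑one (in equilibrium with its cyclic hemiketal)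
Conditions: 6 (1.5 equiv), n‑BuLi (1 equiv per 6) then t‑BuLi (2 equiv per 6), THF, −78 °C; add 5, −78 °C, 1 h; AcOH/THF quench at −78 °C
Reagents that add atoms: none beyond the numbered reactants (the aryl group comes from 6)
Why: Br–Li exchange on the lithium phenoxide followed by 1,2‑addition to the lactone stops at the lithium hemiketal at −78 °C, giving mono‑addition without α‑deprotonation, so C2 and C3 are untouched and no phenol protecting group is needed.

**Step 5**
Reactants: 7, the hydroxy ketone / hemiketal
Product: 8, (2'S,3'S,4'R)‑4'‑(3,4‑dimethoxyphenyl)‑6'‑methoxy‑2',3'‑dimethyl‑3',4'‑dihydro‑2'H‑spiro[1,3‑dithiane‑2,1'‑naphthalen]‑7'‑ol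
Conditions: HS(CH2)3SH (1.0 equiv), BF3·OEt2 (3 equiv), CH2Cl2 (0.02 M), −78 °C, 2 h; then warm to 0 °C, 1 h; NaHCO3
Reagents that add atoms: 1,3‑propanedithiol, SCCCS
Why: Lewis‑acid thioketalisation at −78 °C, where the 2‑aryl oxocarbenium/thionium ions do not epimerise at the α‑carbon, removes both the deactivating and the enolisable character of C1, and on warming the 3,4‑dimethoxybenzylic cation undergoes intramolecular Friedel–Crafts alkylation at the unhindered position para to the free OH through a half‑chair with ArB and C3‑Me pseudo‑equatorial and C2‑Me axial, the 3,4‑cis alternatives suffering Ar/Me or Me/S 1,3‑diaxial clashes, so C4 is set (R), trans to C3‑Me.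

**Step 6**
Reactants: 8, the spiro‑dithiane
Product: 9, schisandrone, (2S,3S,4R)‑4‑(3,4‑dimethoxyphenyl)‑7‑hydroxy‑6‑methoxy‑2,3‑dimethyl‑3,4‑dihydronaphthalen‑1(2H)‑one
Conditions: MeI (20 equiv), CaCO3 (5 equiv), MeCN/H2O 9:1, 45 °C
Reagents that add atoms: water, O
Why: Alkylative dithiane hydrolysis under neutral, buffered, non‑oxidising conditions proceeds through a p‑anisyl‑stabilised thionium ion that water captures rapidly, which reveals the ketone without oxidising or methylating the phenol and without enolising C2.

## Compound list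
| No. | Name | SMILES | Role |
|---|---|---|---|
| 1 | meso‑(2R,3S)‑2,3‑dimethylsuccinic acid | OC(=O)[C@@H](C)[C@@H](C)C(=O)O | starting material |
| 2 | cis‑(3R,4S)‑3,4‑dimethyldihydrofuran‑2,5‑dione | O=C1[C@@H](C)[C@@H](C)C(=O)O1 | intermediate |
| 3 | 4‑bromo‑1,2‑dimethoxybenzene | COc1ccc(Br)cc1OC | starting material |
| 4 | (2S,3R)‑4‑(3,4‑dimethoxyphenyl)‑2,3‑dimethyl‑4‑oxobutanoic acid | OC(=O)[C@@H](C)[C@@H](C)C(=O)c1ccc(OC)c(OC)c1 | intermediate |
| 5 | (3S,4R,5R)‑5‑(3,4‑dimethoxyphenyl)‑3,4‑dimethyldihydrofuran‑2(3H)‑one | O=C1[C@@H](C)[C@@H](C)[C@@H](O1)c2ccc(OC)c(OC)c2 | intermediate |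
| 6 | 5‑bromo‑2‑methoxyphenol | COc1ccc(Br)cc1O | starting material |
| 7 | (2S,3R,4R)‑4‑(3,4‑dimethoxyphenyl)‑4‑hydroxy‑1‑(3‑hydroxy‑4‑methoxyphenyl)‑2,3‑dimethylbutan‑1‑one | COc1ccc(cc1O)C(=O)[C@@H](C)[C@@H](C)[C@@H](O)c1ccc(OC)c(OC)c1 | intermediate |
| 8 | (2'S,3'S,4'R)‑spiro‑dithiane tetralin (C1 thioketal of 9) | COc1cc2c(cc1O)C1(SCCCS1)[C@@H](C)[C@@H](C)[C@@H]2c1ccc(OC)c(OC)c1 | intermediate |
| 9 | schisandrone (2S,3S,4R) | COc1cc2c(cc1O)C(=O)[C@@H](C)[C@@H](C)[C@@H]2c1ccc(OC)c(OC)c1 | target |

## Step count and risks
Total steps: 6. Longest linear sequence: 6 (1 → 2 → 4 → 5 → 7 → 8 → 9). Compounds 3 and 6 are used as purchased, and no protecting groups are used.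

**Steps most likely to fail**
1. **Step 5.**
   - Failure modes: C2 could scramble through oxocarbenium/enol‑ether equilibration before masking is complete. Sulfur could trap the C4 cation. E1 loss of C3–H could erode the stereochemistry.
   - Fallback: give up carrying C2 through the closure. Convert 7 into the 1‑aroyl‑2‑aryl donor–acceptor cyclopropane (C4 mesylate, then 3‑exo‑tet enolate closure). Run a SnCl4 homo‑Nazarov‑type ring‑opening cyclisation to the tetralone enolate. Then set C2 last by kinetic axial protonation anti to C3‑Me.
2. **Step 4.**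
   - Failure modes: the dianion may be poorly soluble, may add twice, or may enolise the lactone.
   - Fallback: swap the order of aryl introduction. Run the Rh desymmetrisation with the O‑silylated ring‑A arylzinc and the antipodal ligand, so the C1 ketone is formed catalytically. Thioketalise that keto acid, build the ArB carbinol from the acid terminus (Weinreb amide, ArB‑MgBr, NaBH4), and close with TFA.
3. **Step 2.**
   - Failure modes: the ee or yield may be insufficient with the arylzinc generated in situ.
   - Fallback: separate desymmetrisation from C–C bond formation. Use cinchona‑alkaloid ((DHQD)2AQN or (DHQ)2AQN)‑catalysed methanolysis of 2 to give the hemiester. Convert its acid terminus to a thioester and perform a Pd‑catalysed Fukuyama/Negishi ketone synthesis with ArB‑ZnX. Reduction then lactonises onto the methyl ester to give the same lactone 5.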